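**Retrosynthetic overview** (cyclopenta[c]pyridine numbering: N2, C3 side chain, C4a/C7a fusion, C5 carbinol, C6 ether carbon, C7 ketone)

1. The C3–dienyl bond is cut last: Stille coupling of chloropyridine 14 with the (1E,3E,5S)-dienylstannane 22, whose stereocentre comes from (S)-2-methylbutan-1-ol.
2. The strategy rests on the two oxygens on the adjacent quaternary carbons C5 (OH, CO2Me) and C6 (OMe, Me) of the cyclopentanone ring: they are trans, which is the pattern of anti opening of a C5–C6 oxirane, so 14 comes from methanolysis at C6 of the (5R,6R)-epoxide 13.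
3. Epoxide 13 comes from the flat, achiral aza-indenone 11 by catalytic enantioselective nucleophilic epoxidation with tert-butyl hydroperoxide, which sets C5 and C6 together.
4. Indenone 11 comes from indanone 9, itself made by SNAr of a malonate on methyl 4,6-dichloronicotinate, alkylation with a bromoacetate, Dieckmann closure, C-methylation and double decarboxylation.
5. Ring order: pyridine (bought), then cyclopentanone (Dieckmann), then oxirane (key step), which is opened again.

Key step: step 5

Remark on the chemistry: which pseudoenantiomeric cinchona salt gives the (5R,6R) epoxide cannot be predicted with certainty; the choice would be fixed in a first screen.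

**Step 1**
Reactants: 1 methyl 4,6-dichloronicotinate; 2 tert-butyl methyl malonate; 3 tert-butyl bromoacetate
Product: 5 racemic 1,2-di-tert-butyl 1-methyl 1-[2-chloro-5-(methoxycarbonyl)pyridin-4-yl]ethane-1,1,2-tricarboxylate, via cesium arylmalonate enolate 4 (not isolated)
Conditions: 2 (1.05 equiv), Cs2CO3 (2.5 equiv), DMSO, 60 °C; then 3 (1.3 equiv), rt
Reagents that add atoms: none
Why: SNAr through a Meisenheimer adduct at C4 of 1 (the chloride ortho to the ester and para to the ring nitrogen, the site 4,6-dichloronicotinates are known to give up first), then SN2 alkylation of the stabilized arylmalonate anion by the α-bromo ester in the same flask, which builds the quaternary carbon that becomes C5; the anionic malonate protects the ring from a second substitution.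

**Step 2**
Reactants: 5
Product: 7 5,6-di-tert-butyl 5-methyl 3-chloro-6-methyl-7-oxo-6,7-dihydro-5H-cyclopenta[c]pyridine-5,5,6-tricarboxylate (racemic diastereomer mixture), via potassium keto ester enolate 6 (not isolated)
Conditions: t-BuOK (1.3 equiv), THF, 0 °C to rt; then MeI (3 equiv), rt
Reagents that add atoms: iodomethane, CI
Why: Dieckmann condensation in which the only enolizable position, the CH2 of the tert-butyl acetate arm, attacks the neighbouring nicotinate ester to close the five-membered ketone (helped by the gem-disubstituted C5), and the resulting β-keto ester enolate is C-methylated by the small electrophile MeI; the stereocentres formed are removed in steps 3 and 4.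

**Step 3**
Reactants: 7
Product: 9 methyl 3-chloro-6-methyl-7-oxo-6,7-dihydro-5H-cyclopenta[c]pyridine-5-carboxylate (racemic cis/trans mixture), via keto diacid 8 (not isolated)
Conditions: CF3CO2H/CH2Cl2 (1:2), rt; evaporate; toluene, 100 °C
Reagents that add atoms: none
Why: Acidolysis of both tert-butyl esters (loss of isobutene) leaves the methyl ester untouched, and on warming the β-keto acid at C6 and the aryl malonic half acid at C5 each lose CO2 through a six-membered cyclic transition state.

**Step 4**
Reactants: 9
Product: 11 methyl 3-chloro-6-methyl-7-oxo-7H-cyclopenta[c]pyridine-5-carboxylate, via 6-bromo ketone 10 (not isolated)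
Conditions: Br2 (1.05 equiv), AcOH, rt; evaporate; Et3N (1.5 equiv), CH2Cl2, 0 °C; rapid filtration through silica
Reagents that add atoms: bromine, BrBr (its atom sits only in intermediate 10 and leaves again as bromide)
Why: Acid-catalysed α-bromination of the ketone through its enol, then E1cB dehydrobromination driven by the acidity of C5–H (α to the ester and benzylic to the pyridin-4-yl position); bromination at C5 instead would lead to the same tetrasubstituted alkene.

**Step 5**
Reactants: 11; 12 tert-butyl hydroperoxide
Product: 13 methyl (5R,6R)-3-chloro-5,6-epoxy-6-methyl-7-oxo-6,7-dihydro-5H-cyclopenta[c]pyridine-5-carboxylate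
Conditions: 12 (1.5 equiv, solution in decane), N-(9-anthracenylmethyl)-O-benzylcinchonidinium or -cinchoninium bromide (10 mol%, whichever series gives 5R,6R), powdered K2CO3 (0.5 equiv), toluene, −20 °C
Reagents that add atoms: none
Why: This is a Weitz–Scheffer nucleophilic epoxidation under chiral phase-transfer catalysis, the reaction type established for enones and 2,3-disubstituted quinones: the tert-butylperoxide anion, carried into toluene as an ion pair with the cinchona-derived cation, adds in conjugate fashion to the C5=C6 bond, whose carbons are each β to a carbonyl (C5 to the C7 ketone, C6 to the ester), and gives a delocalised enolate. The oxirane is then closed by 3-exo-tet attack of the enolate carbon on the proximal peroxide oxygen with loss of tert-butoxide, which regenerates the peroxide anion, so a substoichiometric weak base suffices. Both new stereocentres, C5 and C6, arise in this one event and are tied to each other because a fused oxirane can only be cis; their absolute sense is set by the catalyst, whose ammonium centre, screened by the anthracenylmethyl, benzyl and quinoline groups, should present the peroxide to one face of the flat bicycle. The only selectivity needed is therefore enantioface selectivity. The substrate helps because the alkene is planar, strained, doubly activated and has no α-hydrogen (only the weakly acidic vinylogous hydrogens of the C6 methyl), so addition should be fast at low temperature, and the uncatalysed background is held down because the peroxide salt is insoluble in toluene without the catalyst.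

**Step 6**
Reactants: 13
Product: 14 methyl (5R,6S)-3-chloro-5-hydroxy-6-methoxy-6-methyl-7-oxo-6,7-dihydro-5H-cyclopenta[c]pyridine-5-carboxylate
Conditions: CF3SO3H (2 equiv), dry MeOH, 0 °C to 40 °C; NaHCO3 work-up
Reagents that add atoms: methanol, CO
Why: Acid-catalysed epoxide alcoholysis in its borderline SN2 mode: positive charge at C5 is opposed by the ester on that carbon and by the electron-poor, partly protonated pyridine ring, whereas C6 carries a methyl group and is β to the ester (the site at which glycidic esters open), so methanol should enter at C6 from the face opposite the oxirane oxygen, keeping C5 as (R) and inverting C6 to (S) to give the trans hydroxy ether; the methyl ester cannot be changed by transesterification in methanol.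

**Step 7**
Reactants: 15 (S)-2-methylbutan-1-ol; 16 ethyl 2-(triphenylphosphoranylidene)propanoate
Product: 18 ethyl (2E,4S)-2,4-dimethylhex-2-enoate, via (S)-2-methylbutanal 17 (not isolated)
Conditions: TEMPO (10 mol%), PhI(OAc)2 (1.1 equiv), CH2Cl2, rt; then 16 (1.3 equiv), rt
Reagents that add atoms: none
Why: Oxoammonium oxidation under near-neutral conditions should not epimerise the α-stereocentre, and the volatile aldehyde is trapped at once in a Wittig reaction with the stabilized α-methyl ylide, which is E-selective.

**Step 8**
Reactants: 18
Product: 19 (2E,4S)-2,4-dimethylhex-2-en-1-ol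
Conditions: i-Bu2AlH (2.2 equiv), CH2Cl2, −78 °C; Rochelle salt work-up
Reagents that add atoms: none
Why: 1,2-Reduction of the unsaturated ester by DIBAL-H to the allylic alcohol without touching the alkene geometry or the stereocentre.

**Step 9**
Reactants: 19
Product: 20 (2E,4S)-2,4-dimethylhex-2-enal
Conditions: activated MnO2 (excess), CH2Cl2, rt
Reagents that add atoms: none
Why: Selective allylic oxidation on the MnO2 surface under neutral conditions, which should leave the γ-stereocentre and the E alkene unchanged.

**Step 10**
Reactants: 20
Product: 21 (3E,5S)-3,5-dimethylhept-3-en-1-yne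
Conditions: Me3SiCHN2 (1.2 equiv), n-BuLi (1.2 equiv), THF, −78 °C to rt
Reagents that add atoms: trimethylsilyldiazomethane, C[Si](C)(C)C=[N+]=[N-]
Why: Colvin homologation: lithiated trimethylsilyldiazomethane adds to the aldehyde, Peterson elimination gives a diazoalkene, and loss of N2 with 1,2-hydrogen shift of the alkylidene carbene gives the terminal enyne; the fast addition at −78 °C outruns γ-deprotonation.

**Step 11**
Reactants: 21
Product: 22 tributyl[(1E,3E,5S)-3,5-dimethylhepta-1,3-dien-1-yl]stannane
Conditions: Bu3SnH (1.2 equiv), PdCl2(PPh3)2 (2 mol%), THF, 0 °C; chromatography on Et3N-treated silica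
Reagents that add atoms: tributyltin hydride, CCCC[SnH](CCCC)CCCC
Why: Palladium-catalysed hydrostannation (the precatalyst is reduced to zerovalent palladium by the tin hydride) is a syn addition across the terminal alkyne that places tin on the terminal carbon, away from the branched alkenyl substituent, and so should give the (1E) dienylstannane.

**Step 12**
Reactants: 14; 22
Product: 23 methyl (5R,6S)-3-[(1E,3E,5S)-3,5-dimethylhepta-1,3-dien-1-yl]-5-hydroxy-6-methoxy-6-methyl-7-oxo-6,7-dihydro-5H-cyclopenta[c]pyridine-5-carboxylate
Conditions: 22 (1.3 equiv), Pd(PPh3)4 (5 mol%), degassed 1,4-dioxane, 90 °C, dark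
Reagents that add atoms: none
Why: Stille coupling: zerovalent palladium inserts into the C–Cl bond of the 2-chloropyridine, which is activated by the ring nitrogen and the para acyl group, the alkenyl group is transferred from tin with retention of geometry, and the base-free conditions spare the tertiary β-hydroxy ketone and all three stereocentres.

**Compound list**

1 | methyl 4,6-dichloronicotinate | COC(=O)c1cnc(Cl)cc1Cl | starting material
2 | tert-butyl methyl malonate | COC(=O)CC(=O)OC(C)(C)C | starting material
3 | tert-butyl bromoacetate | CC(C)(C)OC(=O)CBr | starting material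
4 | cesium enolate of 1-tert-butyl 3-methyl 2-[2-chloro-5-(methoxycarbonyl)pyridin-4-yl]propanedioate | COC(=O)c1cnc(Cl)cc1C(C(=O)OC(C)(C)C)=C([O-])OC.[Cs+] | intermediate
5 | 1,2-di-tert-butyl 1-methyl 1-[2-chloro-5-(methoxycarbonyl)pyridin-4-yl]ethane-1,1,2-tricarboxylate (racemic) | COC(=O)c1cnc(Cl)cc1C(CC(=O)OC(C)(C)C)(C(=O)OC)C(=O)OC(C)(C)C | intermediate
6 | potassium enolate of 5,6-di-tert-butyl 5-methyl 3-chloro-7-oxo-6,7-dihydro-5H-cyclopenta[c]pyridine-5,5,6-tricarboxylate | COC(=O)C1(C(=O)OC(C)(C)C)c2cc(Cl)ncc2C([O-])=C1C(=O)OC(C)(C)C.[K+] | intermediate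
7 | 5,6-di-tert-butyl 5-methyl 3-chloro-6-methyl-7-oxo-6,7-dihydro-5H-cyclopenta[c]pyridine-5,5,6-tricarboxylate (racemic, diastereomer mixture) | COC(=O)C1(C(=O)OC(C)(C)C)c2cc(Cl)ncc2C(=O)C1(C)C(=O)OC(C)(C)C | intermediate
8 | 3-chloro-5-(methoxycarbonyl)-6-methyl-7-oxo-6,7-dihydro-5H-cyclopenta[c]pyridine-5,6-dicarboxylic acid | COC(=O)C1(C(=O)O)c2cc(Cl)ncc2C(=O)C1(C)C(=O)O | intermediate
9 | methyl 3-chloro-6-methyl-7-oxo-6,7-dihydro-5H-cyclopenta[c]pyridine-5-carboxylate (racemic, cis/trans mixture) | COC(=O)C1c2cc(Cl)ncc2C(=O)C1C | intermediate
10 | methyl 6-bromo-3-chloro-6-methyl-7-oxo-6,7-dihydro-5H-cyclopenta[c]pyridine-5-carboxylate | COC(=O)C1c2cc(Cl)ncc2C(=O)C1(C)Br | intermediate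
11 | methyl 3-chloro-6-methyl-7-oxo-7H-cyclopenta[c]pyridine-5-carboxylate | COC(=O)C1=C(C)C(=O)c2cnc(Cl)cc12 | intermediate
12 | tert-butyl hydroperoxide | CC(C)(C)OO | starting material
13 | methyl (5R,6R)-3-chloro-5,6-epoxy-6-methyl-7-oxo-6,7-dihydro-5H-cyclopenta[c]pyridine-5-carboxylate | Clc1cc2c(cn1)C(=O)[C@]3(C)O[C@]23C(=O)OC | intermediate
14 | methyl (5R,6S)-3-chloro-5-hydroxy-6-methoxy-6-methyl-7-oxo-6,7-dihydro-5H-cyclopenta[c]pyridine-5-carboxylate | Clc1cc2c(cn1)C(=O)[C@@](C)(OC)[C@@]2(O)C(=O)OC | intermediate
15 | (S)-2-methylbutan-1-ol | CC[C@H](C)CO | starting material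
16 | ethyl 2-(triphenylphosphoranylidene)propanoate | CCOC(=O)C(C)=P(c1ccccc1)(c1ccccc1)c1ccccc1 | starting material
17 | (S)-2-methylbutanal | CC[C@H](C)C=O | intermediate
18 | ethyl (2E,4S)-2,4-dimethylhex-2-enoate | CC[C@H](C)/C=C(\C)C(=O)OCC | intermediate
19 | (2E,4S)-2,4-dimethylhex-2-en-1-ol | CC[C@H](C)/C=C(\C)CO | intermediate
20 | (2E,4S)-2,4-dimethylhex-2-enal | CC[C@H](C)/C=C(\C)C=O | intermediate
21 | (3E,5S)-3,5-dimethylhept-3-en-1-yne | CC[C@H](C)/C=C(\C)C#C | intermediate
22 | tributyl[(1E,3E,5S)-3,5-dimethylhepta-1,3-dien-1-yl]stannane | CC[C@H](C)/C=C(C)/C=C/[Sn](CCCC)(CCCC)CCCC | intermediate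
23 | methyl (5R,6S)-3-[(1E,3E,5S)-3,5-dimethylhepta-1,3-dien-1-yl]-5-hydroxy-6-methoxy-6-methyl-7-oxo-6,7-dihydro-5H-cyclopenta[c]pyridine-5-carboxylate | CC[C@H](C)/C=C(C)/C=C/c1cc2c(cn1)C(=O)[C@@](C)(OC)[C@@]2(O)C(=O)OC | target

**Step count**

Total: 12 steps. Longest linear sequence: 7 steps (steps 1 to 6, then step 12); the side chain takes steps 7 to 11.

**Steps most likely to fail**

1. Step 5. The ion pair may discriminate poorly between the two faces of a flat substrate that has no directing group, or the basic peroxide may attack the ketone and degrade the indenone. The fallback sets out from 11: racemic Weitz–Scheffer epoxidation with 12 and DBU in CH2Cl2 at 0 °C would give the racemic cis-epoxide methyl (5R*,6R*)-3-chloro-5,6-epoxy-6-methyl-7-oxo-6,7-dihydro-5H-cyclopenta[c]pyridine-5-carboxylate F1. This would be resolved by preparative supercritical-fluid chromatography on a chiral stationary phase. The (5R,6R) enantiomer is 13, where the route is rejoined, and the (5S,6S) enantiomer F2 is set aside.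

2. Step 6. Methanol may attack C5 instead of C6, or a cationic C6 may trigger acyl or aryl migration, because both oxirane carbons are quaternary and each is next to a carbonyl group. The fallback sets out from 13: Luche reduction (NaBH4, CeCl3·7H2O, MeOH, −40 °C) of the C7 ketone would give the epoxy alcohol methyl (5R,6S,7RS)-3-chloro-5,6-epoxy-7-hydroxy-6-methyl-6,7-dihydro-5H-cyclopenta[c]pyridine-5-carboxylate F3, either C7 epimer being usable. With no carbonyl left next to C6, acid methanolysis (CF3SO3H, MeOH) would follow the known course of glycidic esters, attack at the carbon β to the ester with inversion, and give methyl (5R,6R,7RS)-3-chloro-5,7-dihydroxy-6-methoxy-6-methyl-6,7-dihydro-5H-cyclopenta[c]pyridine-5-carboxylate F4. Oxidation of the secondary benzylic alcohol with Dess–Martin periodinane in CH2Cl2 would return 14.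

3. Step 4. Over-bromination, or amine-induced conjugate addition and oligomerisation of the very electrophilic indenone during dehydrobromination, may erode the material. The fallback sets out from 9: deprotonation with KN(SiMe3)2 in THF at −78 °C and hydroxylation of the enolate with 2-(phenylsulfonyl)-3-phenyloxaziridine would give the tertiary alcohol methyl 3-chloro-5-hydroxy-6-methyl-7-oxo-6,7-dihydro-5H-cyclopenta[c]pyridine-5-carboxylate F5, a β-hydroxy ketone. Amine-free, acid-catalysed dehydration through the ketone enol (TsOH, toluene, 90 °C) would give 11; hydroxylation at C6 instead would converge on the same alkene.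

**Further compounds**

F1 | step 5 | methyl (5R*,6R*)-3-chloro-5,6-epoxy-6-methyl-7-oxo-6,7-dihydro-5H-cyclopenta[c]pyridine-5-carboxylate (racemic cis-epoxide) | COC(=O)C12OC1(C)C(=O)c1cnc(Cl)cc12
F2 | step 5 | methyl (5S,6S)-3-chloro-5,6-epoxy-6-methyl-7-oxo-6,7-dihydro-5H-cyclopenta[c]pyridine-5-carboxylate | Clc1cc2c(cn1)C(=O)[C@@]3(C)O[C@@]23C(=O)OC
F3 | step 6 | methyl (5R,6S,7RS)-3-chloro-5,6-epoxy-7-hydroxy-6-methyl-6,7-dihydro-5H-cyclopenta[c]pyridine-5-carboxylate | Clc1cc2c(cn1)C(O)[C@]3(C)O[C@]23C(=O)OC
F4 | step 6 | methyl (5R,6R,7RS)-3-chloro-5,7-dihydroxy-6-methoxy-6-methyl-6,7-dihydro-5H-cyclopenta[c]pyridine-5-carboxylate | Clc1cc2c(cn1)C(O)[C@@](C)(OC)[C@@]2(O)C(=O)OC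
F5 | step 4 | methyl 3-chloro-5-hydroxy-6-methyl-7-oxo-6,7-dihydro-5H-cyclopenta[c]pyridine-5-carboxylate (racemic, diastereomer mixture) | COC(=O)C1(O)c2cc(Cl)ncc2C(=O)C1C
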